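## The problem

Arthonioic acid (21) is a depside with no stereocentre and no ring to build. Ring A, a 2,4-dihydroxy-6-(2-oxoheptyl)benzoyl unit, is held as an aryl ester on O4 of ring B, a 2-methoxy-6-(2-oxoheptyl)benzoic acid (C1 carries the carboxyl carbon in each ring). The difficulty is chemoselectivity. On each ring the ketone of the C6 chain and the C1 carboxyl carbon close to a 3-pentylisocoumarin (an enol lactone) as soon as that carboxyl is free under acid or is activated for acylation. On ring A this closure would expel the ring B phenol, so the depside link itself is at stake. The link is the aryl ester of a doubly ortho-substituted benzoic acid: slow to make and, once made, open to phenoxide, alkoxide and hydroxide. Both rings share one resorcinol pattern but need different oxygen substitution, so on ring B the chelated ortho oxygen (to be methylated) must be told apart from the para oxygen (to be acylated). The chain must be attached through its terminal CH2, not through C3 of the heptanone. A late, twofold solution is possible because C6 of ring A and C6 of ring B are the same kind of carbon: sp2, ortho to an ester carbonyl and meta to the ring oxygens. Two C6–Br bonds can therefore pass through the esterification as inert placeholders and then be turned together into the two C6–CH2 bonds.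

## Retrosynthesis

**21 to 20.** The three O–CH2Ph bonds are cut: two phenolic ethers on ring A and the ester on ring B. Benzyl is preferred to methyl, acetyl or tert-butyl because all three groups leave in one hydrogenolysis with neither acid nor base, which the keto acid and the depside ester need. Precursor 20 has the same skeleton but no acidic proton, which the organometallic step before it requires. The forward reaction must spare two dialkyl ketones and the aryl ester.

**20 to 13 and two molecules of 16.** The C6–CH2 bond of ring A and the C6–CH2 bond of ring B are cut in one stroke. The neighbouring cut, CH2–C(=O), would need a benzylic halide or metal ortho to an ester, which invites phthalide closure. Cutting the depside first would put an activated ring A carboxyl beside its own ketone chain, which invites the isocoumarin. Dibromide 13 carries no ketone, cannot lactonize, and turns two chain syntheses into one operation. The forward step must form two aryl–CH2 bonds under near-neutral conditions, at the terminal carbon of the heptanone unit only, and leave three esters untouched.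

**16 to 14.** The O–Si bond is cut, through lithium enolate 15. The terminal enol silane is the kinetic isomer of a methyl ketone and stores the regiochemistry that the coupling later reads out. The forward reaction needs deprotonation under irreversible conditions and O-silylation.

**13 to 6 and 11.** The depside C(=O)–O4 bond is cut, through acid chloride 12. With bromine in place of both chains this is an ordinary acylation of a phenol by a hindered aroyl chloride. Neither partner has a ketone or a free carboxyl, and the ring B carboxyl is already a benzyl ester. The forward reaction must overcome the two ortho substituents of the acid.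

**6 to 5 to 3 and 4.** The oxidation level is stepped back from acid to aldehyde and the two O–benzyl bonds are cut. The carboxyl carbon is carried as a formyl group because electrophilic formylation places it exactly, and the oxidation is placed after benzylation because free resorcinol hydroxyls do not survive chlorite.

**11 to 10, 9, 8, 7 and 3.** In turn: the O4 acetal, the ester O–benzyl bond, the aldehyde-to-acid oxidation, the O2–CH3 bond and the O4–CH2OMe bond. A methoxymethyl group is chosen for O4 because it survives base, chlorite and carboxylate alkylation and is removed by mild acid beside a benzyl ester. A benzyl ether could not later be told from that ester. The differentiation of the two oxygens rests on the hydrogen bond from the ortho hydroxyl to the aldehyde in 3.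

**3 to 1.** The ring–CHO bond is cut, through iminium salt 2. Both halves converge on this one aldehyde. Formylation para to one hydroxyl and ortho to the other places the carbon between OH and Br, and the bromine is already present in commercial 1.

## Roads not taken

**Alternative 1:** ring B is built from acyclic parts by cutting its C1–C2 and C5–C6 bonds. In the forward step the ketene-acetal diene A2 adds to the ketal-protected ynoate A3, and loss of methanol and of the silyl group gives phenol A1. Its merit is real: A1 arrives with O2 methylated, O4 free, the benzyl ester in place and the chain present. The chosen route spends steps 4 to 8 on that differentiation and is the weaker of the two on this point. The weak points are these: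
- It solves one ring only. Ring A still needs its chain by a second, different method.
- Both ketones must travel as dioxolanes because the ring A acid has to be activated with its chain present.
- The ketals come off under aqueous acid, the very condition under which the ring A ketone can enol-lactonize onto the depside carbonyl.
- A3 needs several steps of its own, β-alkyl ynoates are sluggish dienophiles, and A2 is hydrolytically fragile.

Against the elegance at ring B, the chosen plan offers one aldehyde (3) for both rings, one reaction for both chains, no ketal and no acid at the end.

**Alternative 2:** the CH2–C(=O) bond of both chains is cut. The bis(chloromethyl) depside A5 and hexanoyl chloride A6 are reduced at a cathode with NiBr2(2,2'-bipyridine) and a sacrificial Mg anode. Zerovalent nickel inserts into each benzylic C–Cl bond and the benzylnickel species is acylated, giving A4. The merits are cheap methyl-bearing (orsellinate-type) rings, no tin or palladium, and no enolate regiochemistry question, since the carbonyl position is fixed by the acyl chloride. In raw-material cost and atom economy this route is ahead of the chosen one. The weak points are structural: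
- A chloromethyl group ortho to an ester is set up for phthalide closure. On ring B this costs the tert-butyl group; on ring A it expels the ring B phenoxide. The risk exists when A5 is made and during electrolysis as Lewis-acidic magnesium salts build up.
- Benzylic halogenation of two electron-rich rings competes with nuclear halogenation.
- Homocoupling to bibenzyls and reduction to methyl are the usual leaks of cross-electrophile coupling.
- A4 still needs two more steps. Two aryl acetates must be removed beside the depside aryl ester, and the tert-butyl ester must be removed with acid beside an ortho ketone chain.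

The chosen plan sets against this a precursor (13) whose sp2 C–Br bonds cannot be displaced by a neighbouring carboxyl, a neutral coupling, and one neutral deprotection.

**Alternative 3:** the depside carbonyl is cut on both sides, C1(ring A)–C(=O) and C(=O)–O4(ring B). Aryl iodide A8, carbon monoxide A9 and phenol A1 combine under Pd(OAc)2, Xantphos and NEt3 to give the bis-dioxolane A7. Its merit is that the hindered ring A acid is never made or activated, so ring A needs no formylation and no oxidation. For the ester bond itself this is the better idea. The weak points are these:
- A8 is electron-rich and flanked by two ortho substituents, and A1 is an electron-poor phenol, so ester-forming capture of the acylpalladium is slow. Hydrodehalogenation and direct C–O coupling can compete.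
- Regioselective iodination to A8 is not assured, because the position between the two benzyloxy groups competes.
- Both chains must be installed separately on the two halves and ketalized.
- The endgame needs acid deketalization plus hydrogenolysis.

The chosen plan forms its ester by a textbook acylation of ketone-free partners, installs both chains in one flask, and has a one-step neutral endgame.

Key step: step 11

Remark on the chemistry: tin enolate 17 is written O-bound; it equilibrates with its C-bound form (1-(tributylstannyl)heptan-2-one), and either can deliver the enolate to palladium.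

## Steps

Step 1
Reactants: 1 5-bromoresorcinol
Product: 3 2-bromo-4,6-dihydroxybenzaldehyde, via aryl iminium chloride 2 (not isolated)
Conditions: POCl3, DMF, MeCN, 0 °C to rt; then H2O, 50 °C
Reagents that add atoms: N,N-dimethylformamide, CN(C)C=O; water, O
Why: Vilsmeier–Haack formylation; the chloroiminium ion should attack the ring carbon para to one hydroxyl and ortho to the other (between OH and Br), the position taken in orcinol and in 1-bromo-3,5-dimethoxybenzene, and iminium salt 2 is hydrolysed to the aldehyde on aqueous work-up.

Step 2
Reactants: 3 2-bromo-4,6-dihydroxybenzaldehyde; 4 benzyl bromide (2.4 equiv)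
Product: 5 2,4-bis(benzyloxy)-6-bromobenzaldehyde
Conditions: K2CO3, DMF, 60 °C
Reagents that add atoms: none
Why: Williamson etherification; K2CO3 in warm DMF should alkylate the chelated ortho hydroxyl as well as the para one, and the non-enolizable aldehyde is inert to the base.

Step 3
Reactants: 5 2,4-bis(benzyloxy)-6-bromobenzaldehyde
Product: 6 2,4-bis(benzyloxy)-6-bromobenzoic acid
Conditions: NaClO2, NaH2PO4, 2-methyl-2-butene, t-BuOH/THF/H2O, rt
Reagents that add atoms: sodium chlorite, [Na+].[O-]Cl=O
Why: Pinnick oxidation; chlorous acid converts the hindered aryl aldehyde into the acid without touching benzyl ethers or the C–Br bond, and the alkene scavenger removes HOCl before it can chlorinate the electron-rich ring.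

Step 4
Reactants: 3 2-bromo-4,6-dihydroxybenzaldehyde
Product: 7 2-bromo-6-hydroxy-4-(methoxymethoxy)benzaldehyde
Conditions: MeOCH2Cl (1.05 equiv), i-Pr2NEt, CH2Cl2, 0 °C
Reagents that add atoms: chloromethyl methyl ether, COCCl
Why: Selective O-alkylation; the ortho hydroxyl is tied up in a hydrogen bond to the aldehyde, so one equivalent of the chloromethyl ether with a hindered amine should react only at the para hydroxyl, the usual selectivity of 2,4-dihydroxybenzaldehydes.

Step 5
Reactants: 7 2-bromo-6-hydroxy-4-(methoxymethoxy)benzaldehyde
Product: 8 2-bromo-6-methoxy-4-(methoxymethoxy)benzaldehyde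
Conditions: MeI, K2CO3, DMF, 40 °C
Reagents that add atoms: iodomethane, CI
Why: Williamson methylation of the remaining chelated phenol; the methoxymethyl acetal is stable to base.

Step 6
Reactants: 8 2-bromo-6-methoxy-4-(methoxymethoxy)benzaldehyde
Product: 9 2-bromo-6-methoxy-4-(methoxymethoxy)benzoic acid
Conditions: NaClO2, NaH2PO4, 2-methyl-2-butene, t-BuOH/THF/H2O, rt
Reagents that add atoms: sodium chlorite, [Na+].[O-]Cl=O
Why: Pinnick oxidation; the phosphate buffer keeps the medium only weakly acidic, which an aryl methoxymethyl ether tolerates, and the scavenger protects the activated ring.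

Step 7
Reactants: 9 2-bromo-6-methoxy-4-(methoxymethoxy)benzoic acid; 4 benzyl bromide
Product: 10 benzyl 2-bromo-6-methoxy-4-(methoxymethoxy)benzoate
Conditions: K2CO3, DMF, rt
Reagents that add atoms: none
Why: Carboxylate O-alkylation (SN2 at the benzylic carbon); this avoids addition to the doubly ortho-substituted carbonyl, where Fischer esterification would fail.

Step 8
Reactants: 10 benzyl 2-bromo-6-methoxy-4-(methoxymethoxy)benzoate
Product: 11 benzyl 2-bromo-4-hydroxy-6-methoxybenzoate
Conditions: HCl (3 M in MeOH), THF, 40 °C
Reagents that add atoms: none
Why: Acid-catalysed acetal exchange frees the phenol as dimethoxymethane leaves; the benzyl ester is flanked by two ortho groups and should resist acid-catalysed transesterification, and the aryl methyl ether and bromide are inert.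

Step 9
Reactants: 6 2,4-bis(benzyloxy)-6-bromobenzoic acid; 11 benzyl 2-bromo-4-hydroxy-6-methoxybenzoate
Product: 13 benzyl 4-{[2,4-bis(benzyloxy)-6-bromobenzoyl]oxy}-2-bromo-6-methoxybenzoate, via acid chloride 12 (not isolated)
Conditions: (COCl)2, N,N-dimethylformamide (cat.), CH2Cl2, 0 °C to rt, concentrate; then 11, NEt3, 4-(dimethylamino)pyridine (cat.), CH2Cl2, 0 °C to rt
Reagents that add atoms: none
Why: Acid chloride formation followed by acylation of the phenol through the acylpyridinium ion; neither partner has a ketone chain or a free carboxyl at this stage, so no isocoumarin or mixed-anhydride pathway exists, and the benzyl ester of 11 is inert.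

Step 10
Reactants: 14 heptan-2-one
Product: 16 2-(trimethylsilyloxy)hept-1-ene, via lithium enolate 15 (not isolated)
Conditions: LiN(i-Pr)2 (commercial solution), THF, −78 °C; then Me3SiCl, −78 to 0 °C; non-aqueous work-up, distillation
Reagents that add atoms: chlorotrimethylsilane, C[Si](C)(C)Cl
Why: Kinetic enolization; the hindered amide removes a methyl proton irreversibly at low temperature and O-silylation fixes the terminal enolate 15 as the enol silane, provided the base is kept in slight excess so the enolate cannot equilibrate.

Step 11
Reactants: 13 benzyl 4-{[2,4-bis(benzyloxy)-6-bromobenzoyl]oxy}-2-bromo-6-methoxybenzoate; 16 2-(trimethylsilyloxy)hept-1-ene (2.6 equiv)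
Product: 20 benzyl 4-{[2,4-bis(benzyloxy)-6-(2-oxoheptyl)benzoyl]oxy}-2-methoxy-6-(2-oxoheptyl)benzoate (tribenzyl arthonioic acid), via tributyltin enolate 17 (not isolated), via ring A monoketone 18 (not isolated), via ring B monoketone 19 (not isolated)
Conditions: Pd2(dba)3 (3 mol%), P(t-Bu)3 (12 mol%), Bu3SnF (2.8 equiv), toluene, 85 °C
Reagents that add atoms: none
Why: The reaction type is the known palladium-catalysed arylation of ketone trimethylsilyl enol ethers with aryl bromides under Bu3SnF promotion, run here twice in one flask. Fluoride passes from tin to silicon, giving tin enolate 17 and volatile Me3SiF; zerovalent palladium carrying P(t-Bu)3 inserts into a C–Br bond of 13, 17 transmetalates to the divalent arylpalladium bromide with release of Bu3SnBr, and reductive elimination from the C-bound palladium enolate forms the aryl–CH2 bond. Both C–Br bonds are ortho to an ester carbonyl and meta to the ether oxygens, so each is activated for oxidative addition; whichever reacts first gives monoketone 18 or 19, and a second cycle should convert either into 20. No ring is closed and no stereocentre is formed. The site of arylation in the heptanone unit is fixed by 16: only its terminal CH2 carries the metal, and without a base the enolate cannot move to C3. A second arylation of a product ketone should be suppressed because the ketone is not deprotonated under these neutral conditions and its benzylic CH2 is shielded by the single ortho ester group. The depside and benzyl esters should survive because the only nucleophiles present are a weakly basic tin enolate and sparingly soluble Bu3SnF, and the ketone is delivered in its keto form, which does not attack the neighbouring ester without acid or base.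

Step 12
Reactants: 20 benzyl 4-{[2,4-bis(benzyloxy)-6-(2-oxoheptyl)benzoyl]oxy}-2-methoxy-6-(2-oxoheptyl)benzoate
Product: 21 arthonioic acid
Conditions: H2 (1 atm), Pd/C (10 wt% Pd), EtOAc, rt; filtration and evaporation without acid or base
Reagents that add atoms: none
Why: Catalytic hydrogenolysis cleaves the two benzyl aryl ethers and the benzyl ester as toluene; dialkyl ketones, the aryl ester and the methyl ether are inert at one atmosphere in neutral EtOAc, and the absence of acid and base should keep the freed keto acid from closing to the isocoumarin.

## Compound list

1 | 5-bromoresorcinol (5-bromobenzene-1,3-diol) | Oc1cc(O)cc(Br)c1 | starting material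
2 | N-[(2-bromo-4,6-dihydroxyphenyl)methylidene]-N-methylmethanaminium chloride (aryl iminium chloride) | C[N+](C)=Cc1c(O)cc(O)cc1Br.[Cl-] | intermediate
3 | 2-bromo-4,6-dihydroxybenzaldehyde | O=Cc1c(O)cc(O)cc1Br | intermediate
4 | benzyl bromide | BrCc1ccccc1 | starting material
5 | 2,4-bis(benzyloxy)-6-bromobenzaldehyde | O=Cc1c(OCc2ccccc2)cc(OCc2ccccc2)cc1Br | intermediate
6 | 2,4-bis(benzyloxy)-6-bromobenzoic acid | OC(=O)c1c(OCc2ccccc2)cc(OCc2ccccc2)cc1Br | intermediate
7 | 2-bromo-6-hydroxy-4-(methoxymethoxy)benzaldehyde | O=Cc1c(O)cc(OCOC)cc1Br | intermediate
8 | 2-bromo-6-methoxy-4-(methoxymethoxy)benzaldehyde | O=Cc1c(OC)cc(OCOC)cc1Br | intermediate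
9 | 2-bromo-6-methoxy-4-(methoxymethoxy)benzoic acid | OC(=O)c1c(OC)cc(OCOC)cc1Br | intermediate
10 | benzyl 2-bromo-6-methoxy-4-(methoxymethoxy)benzoate | O=C(OCc1ccccc1)c1c(OC)cc(OCOC)cc1Br | intermediate
11 | benzyl 2-bromo-4-hydroxy-6-methoxybenzoate | O=C(OCc1ccccc1)c1c(OC)cc(O)cc1Br | intermediate
12 | 2,4-bis(benzyloxy)-6-bromobenzoyl chloride | O=C(Cl)c1c(OCc2ccccc2)cc(OCc2ccccc2)cc1Br | intermediate
13 | benzyl 4-{[2,4-bis(benzyloxy)-6-bromobenzoyl]oxy}-2-bromo-6-methoxybenzoate | O=C(Oc1cc(Br)c(C(=O)OCc2ccccc2)c(OC)c1)c1c(Br)cc(OCc2ccccc2)cc1OCc1ccccc1 | intermediate
14 | heptan-2-one | CCCCCC(C)=O | starting material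
15 | lithium hept-1-en-2-olate | [Li+].[O-]C(=C)CCCCC | intermediate
16 | 2-(trimethylsilyloxy)hept-1-ene | C=C(CCCCC)O[Si](C)(C)C | intermediate
17 | tributyl(hept-1-en-2-yloxy)stannane (tributyltin enolate of heptan-2-one) | C=C(CCCCC)O[Sn](CCCC)(CCCC)CCCC | intermediate
18 | benzyl 4-{[2,4-bis(benzyloxy)-6-(2-oxoheptyl)benzoyl]oxy}-2-bromo-6-methoxybenzoate | CCCCCC(=O)Cc1cc(OCc2ccccc2)cc(OCc2ccccc2)c1C(=O)Oc1cc(Br)c(C(=O)OCc2ccccc2)c(OC)c1 | intermediate
19 | benzyl 4-{[2,4-bis(benzyloxy)-6-bromobenzoyl]oxy}-2-methoxy-6-(2-oxoheptyl)benzoate | O=C(Oc1cc(CC(=O)CCCCC)c(C(=O)OCc2ccccc2)c(OC)c1)c1c(Br)cc(OCc2ccccc2)cc1OCc1ccccc1 | intermediate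
20 | benzyl 4-{[2,4-bis(benzyloxy)-6-(2-oxoheptyl)benzoyl]oxy}-2-methoxy-6-(2-oxoheptyl)benzoate (tribenzyl arthonioic acid) | CCCCCC(=O)Cc1cc(OCc2ccccc2)cc(OCc2ccccc2)c1C(=O)Oc1cc(CC(=O)CCCCC)c(C(=O)OCc2ccccc2)c(OC)c1 | intermediate
21 | arthonioic acid, 4-{[2,4-dihydroxy-6-(2-oxoheptyl)benzoyl]oxy}-2-methoxy-6-(2-oxoheptyl)benzoic acid | CCCCCC(=O)Cc1cc(O)cc(O)c1C(=O)Oc1cc(CC(=O)CCCCC)c(C(=O)O)c(OC)c1 | target

## Step count and least certain steps

Total step count: 12. Longest linear sequence: 9 steps from 1 (steps 1, 4, 5, 6, 7, 8, 9, 11, 12).

**Step 11 (key step).** The most likely failures are: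
- stalling after the first coupling at the stage of 18 or 19, as the catalyst decays at a hindered bromide;
- protodebromination;
- loss of the enol silane to adventitious water before fluoride transfer;
- base-free but Lewis-acid-assisted enol lactonization of a product ketone onto the neighbouring aryl ester, which would break the depside.

Fallback, from 13 back to 20: a twofold Stille coupling with tributyl(2-methylideneheptyl)stannane F1, using Pd(PPh3)4 in toluene at 100 °C. F1 would be made from commercial 2-methylhept-1-ene by allylic metalation at the methyl group with n-BuLi and KOt-Bu and a Bu3SnCl quench. The coupling should give benzyl 4-{[2,4-bis(benzyloxy)-6-(2-methylideneheptyl)benzoyl]oxy}-2-methoxy-6-(2-methylideneheptyl)benzoate F2. The allyl unit is symmetrical, so allylic transposition does not matter. Lemieux–Johnson cleavage of the two 1,1-disubstituted alkenes (OsO4 cat., NaIO4, 2,6-lutidine, dioxane/H2O) then reveals both ketones and rejoins the route at 20.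

**Step 1.** The likely failures are poor site selectivity between the carbon flanked by OH and Br and the carbon between the two hydroxyls, and consumption of reagent by O-formylation or O-phosphorylation of the free phenols. Fallback, from 1 back to 3: protect first. O-methylation (MeI, K2CO3, acetone) gives 1-bromo-3,5-dimethoxybenzene F3. Vilsmeier–Haack formylation (POCl3, DMF) proceeds through N-[(2-bromo-4,6-dimethoxyphenyl)methylidene]-N-methylmethanaminium chloride F4 to 2-bromo-4,6-dimethoxybenzaldehyde F5. Twofold demethylation with BBr3 (CH2Cl2, −78 °C to rt) rejoins the route at 3.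

**Step 9.** The likely failure is sluggish addition–elimination at a carbonyl flanked by a benzyloxy group and a bromine, so the weakly nucleophilic phenol stays unacylated and the acid chloride is lost on work-up. Fallback, from 6 and 11 back to 13: change the mechanism from addition–elimination to acylium capture. Treatment of 6 and 11 with (CF3CO)2O in toluene at rt forms 2,4-bis(benzyloxy)-6-bromobenzoic trifluoroacetic anhydride F6. Its ionization to the acylium ion is helped by the two ortho substituents and the two donor oxygens, and 11 captures the ion to give 13.

**Step 12.** The likely failures are slow cleavage of the last, hindered benzyl ether with long contact with the catalyst, slow reduction of a ketone followed by lactonization of the resulting alcohol, and ring–chain closure of the freed keto acid. Fallback, from 20 directly to 21: non-reductive debenzylation with BCl3 and pentamethylbenzene in CH2Cl2 at −78 °C, quenched cold. The benzyl cations are taken up by the arene, and the short, cold exposure should spare the methyl ether and limit acid-promoted lactonization.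

## Further compounds

F1 | step 11 | tributyl(2-methylideneheptyl)stannane | CCCCCC(=C)C[Sn](CCCC)(CCCC)CCCC
F2 | step 11 | benzyl 4-{[2,4-bis(benzyloxy)-6-(2-methylideneheptyl)benzoyl]oxy}-2-methoxy-6-(2-methylideneheptyl)benzoate | CCCCCC(=C)Cc1cc(OCc2ccccc2)cc(OCc2ccccc2)c1C(=O)Oc1cc(CC(=C)CCCCC)c(C(=O)OCc2ccccc2)c(OC)c1
F3 | step 1 | 1-bromo-3,5-dimethoxybenzene | COc1cc(OC)cc(Br)c1
F4 | step 1 | N-[(2-bromo-4,6-dimethoxyphenyl)methylidene]-N-methylmethanaminium chloride | C[N+](C)=Cc1c(OC)cc(OC)cc1Br.[Cl-]
F5 | step 1 | 2-bromo-4,6-dimethoxybenzaldehyde | O=Cc1c(OC)cc(OC)cc1Br
F6 | step 9 | 2,4-bis(benzyloxy)-6-bromobenzoic trifluoroacetic anhydride | O=C(OC(=O)C(F)(F)F)c1c(OCc2ccccc2)cc(OCc2ccccc2)cc1Br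
F0 | step 12 | none | none
A1 | alternative 1 | benzyl 4-hydroxy-2-methoxy-6-[(2-pentyl-1,3-dioxolan-2-yl)methyl]benzoate | CCCCCC1(Cc2cc(O)cc(OC)c2C(=O)OCc2ccccc2)OCCO1
A2 | alternative 1 | 1,1-dimethoxy-3-(trimethylsilyloxy)buta-1,3-diene | COC(OC)=CC(=C)O[Si](C)(C)C
A3 | alternative 1 | benzyl 4-(2-pentyl-1,3-dioxolan-2-yl)but-2-ynoate | CCCCCC1(CC#CC(=O)OCc2ccccc2)OCCO1
A4 | alternative 2 | tert-butyl 4-{[2,4-diacetoxy-6-(2-oxoheptyl)benzoyl]oxy}-2-methoxy-6-(2-oxoheptyl)benzoate (di-O-acetyl arthonioic acid tert-butyl ester) | CCCCCC(=O)Cc1cc(OC(C)=O)cc(OC(C)=O)c1C(=O)Oc1cc(CC(=O)CCCCC)c(C(=O)OC(C)(C)C)c(OC)c1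
A5 | alternative 2 | tert-butyl 4-{[2,4-diacetoxy-6-(chloromethyl)benzoyl]oxy}-2-(chloromethyl)-6-methoxybenzoate | CC(=O)Oc1cc(CCl)c(C(=O)Oc2cc(CCl)c(C(=O)OC(C)(C)C)c(OC)c2)c(OC(C)=O)c1
A6 | alternative 2 | hexanoyl chloride | CCCCCC(Cl)=O
A7 | alternative 3 | benzyl 4-({2,4-bis(benzyloxy)-6-[(2-pentyl-1,3-dioxolan-2-yl)methyl]benzoyl}oxy)-2-methoxy-6-[(2-pentyl-1,3-dioxolan-2-yl)methyl]benzoate | CCCCCC1(Cc2cc(OCc3ccccc3)cc(OCc3ccccc3)c2C(=O)Oc2cc(CC3(CCCCC)OCCO3)c(C(=O)OCc3ccccc3)c(OC)c2)OCCO1
A8 | alternative 3 | 2-{[3,5-bis(benzyloxy)-2-iodophenyl]methyl}-2-pentyl-1,3-dioxolane | CCCCCC1(Cc2cc(OCc3ccccc3)cc(OCc3ccccc3)c2I)OCCO1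
A9 | alternative 3 | carbon monoxide | [C-]#[O+]
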